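**Retrosynthetic overview**
1. Target 22 ⇐ 21 ⇐ 20 by acetylation and desilylation at C13–O; all rings and stereocentres are already present in 20.
2. 20 ⇐ 16 (key step, one flask). The butenolide ring (O–C6–C7=C11–C12) is carried as a furan. Its photooxygenation makes C6 a ketone, so C4 becomes the β-carbon of a C4=C5–C6=O enone lying four bonds from the enol oxygen on C1 of the C1/C3 β-diketone. O–C4 closure (5-exo) gives the 3(2H)-furanone and quaternary C4; enol-lactonisation of C6=O onto C12 restores the butenolide with the C5=C6 bond.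
3. 16 ⇐ 13 by a ring-expanding Claisen condensation: methyl-ketone carbon C2 attacks lactone carbonyl C1 (γ-lactone → ten-membered carbocycle), and the released C8–O is acylated.
4. 13 ⇐ 9 ⇐ 1: asymmetric 2-(ethoxycarbonyl)allylation/lactonisation sets C8 and face-selective hydrogenation sets C10; the enone arm comes from acetal-directed lithiation, formylation and Wittig reaction on desymmetrised furan-3,4-diyldimethanol.
5. Ring order: furan (purchased) → γ-lactone → ten-membered carbocycle → furanone and butenolide together in the key step.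

Key step: step 10

Remark on locants and assumptions: germacrane numbering is used (ring carbons C1–C10: C1 = enol-ether carbon of the furanone, C3 = its ketone, C4 = quaternary carbon, C8 = senecioate carbon, C10 = CH–CH3; C11/C12/C13 = lactone α-carbon, carbonyl and CH2O); TIPS = tri(propan-2-yl)silyl. The target decodes as 4S,5E,8S,10S. Compounds 1, 7, 10 and 14 are taken as catalogue chemicals. The (4E) geometry drawn for 8–18 is what the Wittig step should give; it is erased in step 10, so either isomer would serve.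

**Step 1**
Reactants: 1 furan-3,4-diyldimethanol
Product: 2 [4-(TIPSOCH2)furan-3-yl]methanol
Conditions: NaH (1.0 equiv), THF, 0 °C → rt; TIPSCl (1.0 equiv)
Reagents that add atoms: chlorotri(propan-2-yl)silane, CC(C)[Si](Cl)(C(C)C)C(C)C
Why: O-Silylation of a symmetrical diol through its sparingly soluble monosodium alkoxide should stop at the mono-ether; no stereocentre is involved.

**Step 2**
Reactants: 2 [4-(TIPSOCH2)furan-3-yl]methanol
Product: 3 4-(TIPSOCH2)furan-3-carbaldehyde
Conditions: activated MnO2 (10 equiv), CH2Cl2, rt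
Reagents that add atoms: none
Why: MnO2 oxidation of a heteroaryl carbinol stops at the aldehyde and leaves the furan and silyl ether intact.

**Step 3**
Reactants: 3 4-(TIPSOCH2)furan-3-carbaldehyde
Product: 4 2-[4-(TIPSOCH2)furan-3-yl]-1,3-dioxolane
Conditions: ethylene glycol (3 equiv), PPTS (5 mol %), benzene, reflux, azeotropic water removal
Reagents that add atoms: ethane-1,2-diol, OCCO
Why: Acid-catalysed acetalisation masks the future C8 aldehyde and installs the group that directs the next metalation; the TIPS ether tolerates PPTS.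

**Step 4**
Reactants: 4 2-[4-(TIPSOCH2)furan-3-yl]-1,3-dioxolane
Product: 6 3-(1,3-dioxolan-2-yl)-4-(TIPSOCH2)furan-2-carbaldehyde, via 2-lithiofuran 5 (not isolated)
Conditions: n-BuLi (1.1 equiv), THF, −78 → −40 °C; DMF (3 equiv), −78 °C → rt; H2O
Reagents that add atoms: N,N-dimethylformamide, CN(C)C=O
Why: Directed ortho-metalation: the dioxolane oxygens chelate lithium and steer deprotonation to the adjacent furan α-position (future C6) rather than the α-position beside the bulky, poorly coordinating CH2OTIPS group, and DMF formylates the aryllithium.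

**Step 5**
Reactants: 6 3-(1,3-dioxolan-2-yl)-4-(TIPSOCH2)furan-2-carbaldehyde; 7 3-(triphenyl-λ5-phosphanylidene)butan-2-one
Product: 8 (3E)-4-[3-(1,3-dioxolan-2-yl)-4-(TIPSOCH2)furan-2-yl]-3-methylbut-3-en-2-one
Conditions: toluene, 100 °C
Reagents that add atoms: none
Why: Wittig olefination with a ketone-stabilised ylide reacts only at the free aldehyde and should give the (E)-α-methyl enone.

**Step 6**
Reactants: 8 (3E)-4-[3-(1,3-dioxolan-2-yl)-4-(TIPSOCH2)furan-2-yl]-3-methylbut-3-en-2-one
Product: 9 2-[(1E)-2-methyl-3-oxobut-1-en-1-yl]-4-(TIPSOCH2)furan-3-carbaldehyde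
Conditions: PPTS (10 mol %), acetone/H2O (10:1), 50 °C
Reagents that add atoms: water, O
Why: Mild acid-catalysed acetal hydrolysis of an electron-rich heteroaryl dioxolane frees the C8 aldehyde without touching the TIPS ether or the enone.

**Step 7**
Reactants: 9 2-[(1E)-2-methyl-3-oxobut-1-en-1-yl]-4-(TIPSOCH2)furan-3-carbaldehyde; 10 ethyl 2-(bromomethyl)prop-2-enoate
Product: 12 (5S)-3-methylidene-5-{2-[(1E)-2-methyl-3-oxobut-1-en-1-yl]-4-(TIPSOCH2)furan-3-yl}oxolan-2-one, via hydroxy ester 11 (not isolated)
Conditions: CrCl2 (10 mol %), chiral carbazole bis(oxazoline) ligand (12 mol %), Mn (2 equiv), TMSCl (1.2 equiv), THF, rt; 1 M HCl, THF; PPTS (cat.), CH2Cl2, rt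
Reagents that add atoms: none
Why: Catalytic asymmetric Nozaki–Hiyama–Kishi 2-(alkoxycarbonyl)allylation is aldehyde-selective; the ligand enantiomer is chosen so that the allylchromium attacks the aldehyde face giving the (S)-carbinol (C8, catalyst control), and γ-hydroxy ester 11 lactonises on acid work-up.

**Step 8**
Reactants: 12 (5S)-3-methylidene-5-{2-[(1E)-2-methyl-3-oxobut-1-en-1-yl]-4-(TIPSOCH2)furan-3-yl}oxolan-2-one
Product: 13 (3S,5S)-3-methyl-5-{2-[(1E)-2-methyl-3-oxobut-1-en-1-yl]-4-(TIPSOCH2)furan-3-yl}oxolan-2-one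
Conditions: H2 (1 atm), RhCl(PPh3)3 (5 mol %), benzene, rt
Reagents that add atoms: none
Why: Homogeneous Rh-catalysed hydrogenation should reduce the 1,1-disubstituted exocyclic alkene before the trisubstituted enone and the furan, delivering H2 to the lactone face anti to the C8 furyl group so that the new C10 methyl is cis to it (substrate control).

**Step 9**
Reactants: 13 (3S,5S)-3-methyl-5-{2-[(1E)-2-methyl-3-oxobut-1-en-1-yl]-4-(TIPSOCH2)furan-3-yl}oxolan-2-one; 14 3-methylbut-2-enoyl chloride
Product: 16 (4E,8S,10S)-1,3-dioxo-13-(TIPS-oxy)-6,12-epoxygermacra-4,6,11-trien-8-yl 3-methylbut-2-enoate, via hydroxy diketone 15 (not isolated)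
Conditions: LDA (1.05 equiv), THF, −78 °C; dilution to 2 mM, → 40 °C; −78 °C, LiHMDS (1.0 equiv), then 14 (1.0 equiv); pH 7 buffer
Reagents that add atoms: none
Why: Ring-expanding intramolecular Claisen condensation: the kinetic methyl-ketone enolate (C2) attacks lactone carbonyl C1 and the tetrahedral intermediate collapses with C1–O cleavage, turning the γ-lactone into the ten-membered β-diketone (driven by diketonate formation, C8 and C10 untouched), and the liberated C8 alkoxide, far more nucleophilic than the lithium diketonate, is acylated in situ.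

**Step 10**
Reactants: 16 (4E,8S,10S)-1,3-dioxo-13-(TIPS-oxy)-6,12-epoxygermacra-4,6,11-trien-8-yl 3-methylbut-2-enoate
Product: 20 (4S,5E,8S,10S)-1,4-epoxy-3-oxo-13-(TIPS-oxy)-8-(3-methylbut-2-enoyloxy)germacra-1,5,7(11)-trien-12,6-olide, via furan endoperoxide 17 (not isolated), via hydroxybutenolide 18 (not isolated), via furanone lactol 19 (not isolated)
Conditions: O2, hν (visible), tetraphenylporphyrin (1 mol %), CH2Cl2, −78 °C; Ar purge; i-Pr2NEt (2.5 equiv), −78 → 0 °C; TFAA (1.5 equiv), pyridine (4 equiv), 0 °C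
Reagents that add atoms: dioxygen, O=O
Why: Singlet oxygen adds [4+2] across the furan (C6/C12) and the amine triggers Kornblum–DeLaMare fragmentation of endoperoxide 17 (only C12 carries H) to hydroxybutenolide 18, the ring tautomer of a (Z)-6-oxo-12-carboxylate in which C4 is the β-carbon of a C4=C5–C6=O enone; the enolate oxygen on C1 of the β-diketone then adds to C4 (oxa-Michael) and, after TFAA activation of the carboxyl group, the C5=C6 enol closes onto C12 (enol-lactonisation). The closest known reaction types are the base-assisted photooxygenation of furans to γ-hydroxybutenolides, the intramolecular oxa-Michael addition of phenol or enol oxygens to ene-diones that gives benzofuran-3(2H)-ones and 3(2H)-furanones, and the dehydration of γ-hydroxybutenolides (γ-keto acids) to γ-ylidenebutenolides. The furanone closes 5-exo-trig (O onto C4) and the butenolide re-closes 5-exo-trig at the acyl carbon, while the ten-membered carbocycle is not touched. C4 is the only new stereocentre and is set under substrate control by the C8/C10-biased conformation of the medium ring: the oxa-Michael step is reversible (retro-addition through the C6 enolate), so both C4=C5 isomers, both lactol epimers and all keto–enol and ring–chain tautomers of 18 should drain into the more stable bridged adduct, expected to be 4S with both ring methyl groups on the convex face, before lactonisation locks it. Regioselectivity (C4, 5-exo, against C5, 6-endo) rests on C3 being part of the diketonate and no longer activating C5, so that the C6 ketone alone polarises the alkene toward C4; chemoselectivity of singlet oxygen for the electron-rich furan over the senecioate and enone alkenes is secured at −78 °C, and the (5E) geometry is enforced because C4 and C7 must be cis within the ring.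

**Step 11**
Reactants: 20 (4S,5E,8S,10S)-1,4-epoxy-3-oxo-13-(TIPS-oxy)-8-(3-methylbut-2-enoyloxy)germacra-1,5,7(11)-trien-12,6-olide
Product: 21 (4S,5E,8S,10S)-1,4-epoxy-13-hydroxy-3-oxo-8-(3-methylbut-2-enoyloxy)germacra-1,5,7(11)-trien-12,6-olide
Conditions: HF·pyridine, pyridine/THF, 0 °C → rt
Reagents that add atoms: none
Why: Fluoride-mediated cleavage of the primary silyl ether under buffered acidic conditions should spare the enol lactone, the vinylogous ester and the senecioate.

**Step 12**
Reactants: 21 (4S,5E,8S,10S)-1,4-epoxy-13-hydroxy-3-oxo-8-(3-methylbut-2-enoyloxy)germacra-1,5,7(11)-trien-12,6-olide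
Product: 22 (4S,5E,8S,10S)-13-acetoxy-1,4-epoxy-3-oxo-8-(3-methylbut-2-enoyloxy)germacra-1,5,7(11)-trien-12,6-olide (CNP0102620.1)
Conditions: Ac2O (1.5 equiv), pyridine, DMAP (5 mol %), CH2Cl2, 0 °C
Reagents that add atoms: acetic anhydride, CC(=O)OC(C)=O
Why: Standard acylation of the only free hydroxyl group; no stereocentre is affected.

**Compound list**
1 | furan-3,4-diyldimethanol | OCc1cocc1CO | starting material
2 | [4-(TIPSOCH2)furan-3-yl]methanol | CC(C)[Si](OCc1cocc1CO)(C(C)C)C(C)C | intermediate
3 | 4-(TIPSOCH2)furan-3-carbaldehyde | CC(C)[Si](OCc1cocc1C=O)(C(C)C)C(C)C | intermediate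
4 | 2-[4-(TIPSOCH2)furan-3-yl]-1,3-dioxolane | CC(C)[Si](OCc1cocc1C1OCCO1)(C(C)C)C(C)C | intermediate
5 | 2-lithio derivative of 4 (Li on the furan carbon next to the dioxolanyl-bearing carbon) | CC(C)[Si](OCc1coc([Li])c1C1OCCO1)(C(C)C)C(C)C | intermediate
6 | 3-(1,3-dioxolan-2-yl)-4-(TIPSOCH2)furan-2-carbaldehyde | CC(C)[Si](OCc1coc(C=O)c1C1OCCO1)(C(C)C)C(C)C | intermediate
7 | 3-(triphenyl-λ5-phosphanylidene)butan-2-one | CC(=O)C(C)=P(c1ccccc1)(c1ccccc1)c1ccccc1 | starting material
8 | (3E)-4-[3-(1,3-dioxolan-2-yl)-4-(TIPSOCH2)furan-2-yl]-3-methylbut-3-en-2-one | CC(=O)/C(C)=C/c1occ(CO[Si](C(C)C)(C(C)C)C(C)C)c1C1OCCO1 | intermediate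
9 | 2-[(1E)-2-methyl-3-oxobut-1-en-1-yl]-4-(TIPSOCH2)furan-3-carbaldehyde | CC(=O)/C(C)=C/c1occ(CO[Si](C(C)C)(C(C)C)C(C)C)c1C=O | intermediate
10 | ethyl 2-(bromomethyl)prop-2-enoate | C=C(CBr)C(=O)OCC | starting material
11 | ethyl (4S)-4-hydroxy-2-methylidene-4-{2-[(1E)-2-methyl-3-oxobut-1-en-1-yl]-4-(TIPSOCH2)furan-3-yl}butanoate | C=C(C[C@H](O)c1c(/C=C(\C)C(C)=O)occ1CO[Si](C(C)C)(C(C)C)C(C)C)C(=O)OCC | intermediate
12 | (5S)-3-methylidene-5-{2-[(1E)-2-methyl-3-oxobut-1-en-1-yl]-4-(TIPSOCH2)furan-3-yl}oxolan-2-one | C=C1C[C@@H](c2c(/C=C(\C)C(C)=O)occ2CO[Si](C(C)C)(C(C)C)C(C)C)OC1=O | intermediate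
13 | (3S,5S)-3-methyl-5-{2-[(1E)-2-methyl-3-oxobut-1-en-1-yl]-4-(TIPSOCH2)furan-3-yl}oxolan-2-one (cis) | C[C@H]1C[C@@H](c2c(/C=C(\C)C(C)=O)occ2CO[Si](C(C)C)(C(C)C)C(C)C)OC1=O | intermediate
14 | 3-methylbut-2-enoyl chloride | CC(C)=CC(Cl)=O | starting material
15 | (4E,8S,10S)-8-hydroxy-13-(TIPS-oxy)-6,12-epoxygermacra-4,6,11-triene-1,3-dione (furan-fused ten-membered β-diketone, formed as its lithium salt) | C/C1=C\c2occ(CO[Si](C(C)C)(C(C)C)C(C)C)c2[C@@H](O)C[C@H](C)C(=O)CC1=O | intermediate
16 | (4E,8S,10S)-1,3-dioxo-13-(TIPS-oxy)-6,12-epoxygermacra-4,6,11-trien-8-yl 3-methylbut-2-enoate | C/C1=C\c2occ(CO[Si](C(C)C)(C(C)C)C(C)C)c2[C@@H](OC(=O)C=C(C)C)C[C@H](C)C(=O)CC1=O | intermediate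
17 | 6,12-epidioxide of 16 (furan endoperoxide; C6 and C12 epimer mixture) | C/C1=C\C23OOC(O2)C(CO[Si](C(C)C)(C(C)C)C(C)C)=C3[C@@H](OC(=O)C=C(C)C)C[C@H](C)C(=O)CC1=O | intermediate
18 | (4E,8S,10S)-6-hydroxy-1,3-dioxo-13-(TIPS-oxy)-8-(3-methylbut-2-enoyloxy)germacra-4,7(11)-dien-12,6-olide (C6 epimers; ring tautomer of the 6-oxo-12-acid) | C/C1=C\C2(O)OC(=O)C(CO[Si](C(C)C)(C(C)C)C(C)C)=C2[C@@H](OC(=O)C=C(C)C)C[C@H](C)C(=O)CC1=O | intermediate
19 | (4S,8S,10S)-1,4-epoxy-6-hydroxy-3-oxo-13-(TIPS-oxy)-8-(3-methylbut-2-enoyloxy)germacra-1,7(11)-dien-12,6-olide (C6 epimers) | CC(C)[Si](OCC1=C2C(O)(C[C@]3(C)OC(=CC3=O)[C@@H](C)C[C@@H]2OC(=O)C=C(C)C)OC1=O)(C(C)C)C(C)C | intermediate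
20 | (4S,5E,8S,10S)-1,4-epoxy-3-oxo-13-(TIPS-oxy)-8-(3-methylbut-2-enoyloxy)germacra-1,5,7(11)-trien-12,6-olide | CC(C)[Si](OCC1=C2/C(=C\[C@]3(C)OC(=CC3=O)[C@@H](C)C[C@@H]2OC(=O)C=C(C)C)OC1=O)(C(C)C)C(C)C | intermediate
21 | (4S,5E,8S,10S)-1,4-epoxy-13-hydroxy-3-oxo-8-(3-methylbut-2-enoyloxy)germacra-1,5,7(11)-trien-12,6-olide | OCC1=C2/C(=C\[C@]3(C)OC(=CC3=O)[C@@H](C)C[C@@H]2OC(=O)C=C(C)C)OC1=O | intermediate
22 | (4S,5E,8S,10S)-13-acetoxy-1,4-epoxy-3-oxo-8-(3-methylbut-2-enoyloxy)germacra-1,5,7(11)-trien-12,6-olide (CNP0102620.1) | CC(=O)OCC1=C2/C(=C\[C@]3(C)OC(=CC3=O)[C@@H](C)C[C@@H]2OC(=O)C=C(C)C)OC1=O | target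

**Step count**
Total: 12 steps. Longest linear sequence: 12 steps (1 → 22).

**Steps most likely to fail**

Step 9. Closure of the strained ten-membered ring may lose to intermolecular acylation, or run back through the transannular hemiketal alkoxide (retro-Claisen) before the diketonate is secured; C10 may also epimerise if enolate equilibration sets in. The fallback abandons the ring expansion for an open-chain acyl donor that cannot revert. It sets out from 13: aminolysis of the lactone with the chloromagnesium amide of N,O-dimethylhydroxylamine (MeNHOMe·HCl, i-PrMgCl, THF, −20 °C) should give (2S,4S)-4-hydroxy-N-methoxy-N,2-dimethyl-4-{2-[(1E)-2-methyl-3-oxobut-1-en-1-yl]-4-(TIPSOCH2)furan-3-yl}butanamide F1. Esterification of its C8 hydroxyl with 3-methylbut-2-enoic acid (DCC, DMAP) should give the corresponding 4-(3-methylbut-2-enoyloxy) amide F2. Treatment with LiHMDS under high dilution should then close the ring by attack of the methyl-ketone enolate on the amide; the chelated tetrahedral adduct collapses only on work-up, and the route is rejoined at 16.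

Step 10. The transannular conjugate addition may show poor facial selectivity at C4, or the enol oxygen may add 6-endo at C5 of the furyl enone before the furan has been oxidised, or lactonisation may stall at the lactol. The fallback replaces the substrate-controlled one-flask cascade by a stepwise, catalyst-controlled sequence. It sets out from 16: photooxygenation and amine treatment alone at −78 °C with isolation of hydroxybutenolide 18; oxa-Michael addition promoted by a bifunctional cinchona-derived squaramide, whose pseudo-enantiomer is chosen to deliver the oxygen to the C4 face that gives 4S, with isolation of 19; then dehydration with TFAA/pyridine, returning to the route at 20. No compound outside the list arises (F0).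

Step 4. Regiocontrol of the lithiation may be lost (metalation beside the CH2OTIPS group, or abstraction of the acetal C–H with fragmentation). The fallback uses a stronger chelating director and a different construction of the enone arm. It sets out from 3: in situ protection as the α-amino alkoxide with lithium N,N,N'-trimethylethylenediamide, ortho-lithiation with n-BuLi and quenching with iodine should give 2-iodo-4-(TIPSOCH2)furan-3-carbaldehyde F3. A Heck reaction of F3 with 3-methylbut-3-en-2-one (Pd(OAc)2, P(o-tol)3, Et3N, MeCN, 80 °C) should then give the (E)-enone aldehyde directly, rejoining the route at 9 and bypassing steps 3–6.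

**Further compounds**
F1 | step 9 | (2S,4S)-4-hydroxy-N-methoxy-N,2-dimethyl-4-{2-[(1E)-2-methyl-3-oxobut-1-en-1-yl]-4-(TIPSOCH2)furan-3-yl}butanamide | CON(C)C(=O)[C@@H](C)C[C@H](O)c1c(/C=C(\C)C(C)=O)occ1CO[Si](C(C)C)(C(C)C)C(C)C
F2 | step 9 | (1S,3S)-4-[methoxy(methyl)amino]-3-methyl-1-{2-[(1E)-2-methyl-3-oxobut-1-en-1-yl]-4-(TIPSOCH2)furan-3-yl}-4-oxobutyl 3-methylbut-2-enoate | CON(C)C(=O)[C@@H](C)C[C@H](OC(=O)C=C(C)C)c1c(/C=C(\C)C(C)=O)occ1CO[Si](C(C)C)(C(C)C)C(C)C
F0 | step 10 | none | none
F3 | step 4 | 2-iodo-4-(TIPSOCH2)furan-3-carbaldehyde | O=Cc1c(I)occ1CO[Si](C(C)C)(C(C)C)C(C)C
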